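The route rests on cutting the C5–C6 bond of the cyclopentane (C2–C3–C4–C5–C6): the ring is treated as a contracted p-menthane in which the exocyclic C7 was once a ring carbon lying between C5 and C6. One operation, a Lewis-acid-induced 1,2-shift across an epoxide, moves the siloxy-bearing C5 from C7 to C6, closes the five-membered ring, sets C6 by inversion and unveils C7 as the aldehyde that later carries the polyene. Its substrate is a cyclohexane 2,3-epoxide flanked by a tertiary triethylsilyl ether (future C5) and the C1 carbinol side chain (on future C2), made from (+)-2-carene, whose cyclopropane fixes the C5 configuration.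

Key step: step 7

Remarks on the chemistry (assumptions):
- Carotenoid numbering is used for the target; p-menthane numbering is used for the six-membered intermediates (C1 = methyl carbinol, C4 = carbon bearing the C8 side chain).
- The ring half is drawn from (+)-2-carene (natural (1S,6R) enantiomer) and not from an α-terpinyl ester, because peracid epoxidation of the latter is not face-selective and the epoxide needed (oxygen trans to the side chain) is the one that resists opening at C2; in the carene the cyclopropane dictates this centre.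
- Pseudoionone is used as its (3E,5E) isomer (any 5Z isomer removed by fractional distillation before use).

Step 1
Reactants: 1 (+)-2-carene, (1S,6R)-3,7,7-trimethylbicyclo[4.1.0]hept-2-ene
Product: 2 (+)-trans-2-carene oxide, (1S,2S,3R,6R)-2,3-epoxycarane (oxirane anti to the cyclopropane)
Conditions: mCPBA, NaHCO3, CH2Cl2/H2O, 0 °C
Reagents that add atoms: meta-chloroperbenzoic acid, OOC(=O)c1cccc(Cl)c1
Why: Prilezhaev epoxidation of a trisubstituted alkene; the endo methyl of the gem-dimethylcyclopropane screens the syn face, so the peracid should add anti to the three-membered ring, which sets the tertiary C–O centre that becomes C5 of the target, while the bicarbonate buffer keeps the acid-labile product intact.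

Step 2
Reactants: 2 (+)-trans-2-carene oxide
Product: 3 (1R,4R)-1-methyl-4-(prop-1-en-2-yl)cyclohex-2-en-1-ol (p-mentha-2,8-dien-1-ol with the hydroxyl trans to the isopropenyl group)
Conditions: pyridinium p-toluenesulfonate (5 mol %), CH2Cl2, 0 °C → rt
Reagents that add atoms: none
Why: Acid-catalysed cyclopropylcarbinyl-to-homoallyl epoxide opening followed by E1 loss of a methyl proton; the secondary C–O bond beside the cyclopropane ionises with help from the antiperiplanar cyclopropane bond, the tertiary C–O bond is never broken, so the carbinol keeps its configuration and no new stereocentre is formed.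

Step 3
Reactants: 3 (1R,4R)-1-methyl-4-(prop-1-en-2-yl)cyclohex-2-en-1-ol
Product: 4 triethyl{[(1R,4R)-1-methyl-4-(prop-1-en-2-yl)cyclohex-2-en-1-yl]oxy}silane
Conditions: Et3SiOTf, 2,6-lutidine, CH2Cl2, −78 °C
Reagents that add atoms: triethylsilyl trifluoromethanesulfonate, CC[Si](CC)(CC)OS(=O)(=O)C(F)(F)F
Why: Silylation of a tertiary allylic alcohol with a silyl triflate and a hindered pyridine base; no stereocentre is touched, and capping the C1 oxygen now means it cannot direct the later epoxidation.

Step 4
Reactants: 4 triethyl{[(1R,4R)-1-methyl-4-(prop-1-en-2-yl)cyclohex-2-en-1-yl]oxy}silane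
Product: 6 2-[(1R,4R)-4-methyl-4-(triethylsilyloxy)cyclohex-2-en-1-yl]propan-2-ol, via tertiary hydroperoxide 5 (not isolated)
Conditions: Co(acac)2 (20 mol %), PhSiH3, O2 (1 atm), i-PrOH, rt; then Me2S
Reagents that add atoms: dioxygen, O=O
Why: Mukaiyama hydration, in which hydrogen-atom transfer from a cobalt hydride to the 1,1-disubstituted alkene gives the tertiary C8 radical that is trapped by O2 and reduced to the alcohol; the hindered ring alkene would give only a secondary radical and should stay intact, and C8 (two methyl groups) is not stereogenic.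

Step 5
Reactants: 6 2-[(1R,4R)-4-methyl-4-(triethylsilyloxy)cyclohex-2-en-1-yl]propan-2-ol
Product: 7 (1R,2R,3R,4R)-2,3-epoxy-1-(triethylsilyloxy)-p-menthan-8-ol (oxirane cis to the side chain and to the C1 methyl)
Conditions: VO(acac)2 (5 mol %), t-BuOOH (decane), toluene, rt → 40 °C
Reagents that add atoms: tert-butyl hydroperoxide, CC(C)(C)OO
Why: Vanadium-catalysed hydroxyl-directed epoxidation of a homoallylic alcohol; the C8 alkoxide bound to the vanadium peroxide delivers oxygen to the ring face it occupies, so both epoxide carbons are set cis to the side chain and trans to the capped C1 oxygen.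

Step 6
Reactants: 7 (1R,2R,3R,4R)-2,3-epoxy-1-(triethylsilyloxy)-p-menthan-8-ol
Product: 8 (1R,2R,3R,4R)-2,3-epoxy-1,8-bis(triethylsilyloxy)-p-menthane
Conditions: Et3SiOTf, 2,6-lutidine, CH2Cl2, −78 °C
Reagents that add atoms: triethylsilyl trifluoromethanesulfonate, CC[Si](CC)(CC)OS(=O)(=O)C(F)(F)F
Why: Silylation of the tertiary side-chain alcohol with a silyl triflate and a hindered base at low temperature, where the epoxide should survive; no stereocentre is affected.

Step 7
Reactants: 8 (1R,2R,3R,4R)-2,3-epoxy-1,8-bis(triethylsilyloxy)-p-menthane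
Product: 9 (1R,2R,5R)-2-methyl-2-(triethylsilyloxy)-5-[2-(triethylsilyloxy)propan-2-yl]cyclopentane-1-carbaldehyde (formyl, methyl and side chain on one face)
Conditions: Me3Al (2 equiv), 4-bromo-2,6-di-tert-butylphenol (4 equiv), CH2Cl2, rt, giving MeAl(OAr)2; then 8, −78 → −40 °C; H2O, aq. potassium sodium tartrate
Reagents that add atoms: none
Why: The bulky, oxophilic aluminium aryloxide binds the epoxide oxygen; the C3–O bond (C3 = future C6) lengthens in preference to C2–O because positive charge at C2 would sit next to the electron-withdrawing siloxy carbon C1, and as it does the C1–C2 ring bond shifts to C3 antiperiplanar to the departing oxygen while the oxygen left on C2 becomes the formyl group (semipinacol, Meinwald-type 1,2-shift). The closest known reactions are the aluminium-aryloxide-promoted rearrangement of 2,3-epoxy silyl ethers to β-siloxy aldehydes and the Lewis-acid ring contraction of cyclohexene oxides to cyclopentanecarbaldehydes. The cyclopentane is closed by ring contraction through a suprafacial 1,2-alkyl shift, not by cyclisation of an open chain. The single new stereocentre (C6 of the target) arises with inversion at the epoxide carbon and is therefore dictated by the epoxide configuration set in step 5, while the migrating carbinol carbon (future C5) keeps its configuration. The step needs regioselective C–O cleavage and migration of carbon rather than hydride; the inductive effect of the C1 siloxy group, the high migratory aptitude of an oxygen-bearing tertiary carbon and a very bulky, non-nucleophilic Lewis acid at low temperature should secure both, and the side-chain silyl ether, being cis to the epoxide, cannot open it from the rear.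

Step 8
Reactants: 9 (1R,2R,5R)-2-methyl-2-(triethylsilyloxy)-5-[2-(triethylsilyloxy)propan-2-yl]cyclopentane-1-carbaldehyde; 10 ethyl (2E)-4-(diethoxyphosphoryl)-3-methylbut-2-enoate (triethyl 3-methyl-4-phosphonocrotonate)
Product: 12 ethyl (2E,4E)-3-methyl-5-{(1R,2R,5R)-2-methyl-2-(triethylsilyloxy)-5-[2-(triethylsilyloxy)propan-2-yl]cyclopentyl}penta-2,4-dienoate, via lithiated phosphonate 11 (not isolated)
Conditions: 10, LiN(SiMe3)2, THF, −78 °C; then 9, −78 → 0 °C
Reagents that add atoms: none
Why: Horner–Wadsworth–Emmons olefination with a preformed lithium phosphonate at low temperature; the stabilised, weakly basic anion should add to the hindered formyl group faster than it enolises it, so C6 is not epimerised, the new C7=C8 bond should be E, and the 9E geometry comes from the reagent (any 9Z isomer to be removed by chromatography).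

Step 9
Reactants: 12 ethyl (2E,4E)-3-methyl-5-{(1R,2R,5R)-2-methyl-2-(triethylsilyloxy)-5-[2-(triethylsilyloxy)propan-2-yl]cyclopentyl}penta-2,4-dienoate
Product: 13 (2E,4E)-3-methyl-5-{(1R,2R,5R)-2-methyl-2-(triethylsilyloxy)-5-[2-(triethylsilyloxy)propan-2-yl]cyclopentyl}penta-2,4-dien-1-ol
Conditions: i-Bu2AlH, CH2Cl2, −78 °C; aq. potassium sodium tartrate
Reagents that add atoms: none
Why: 1,2-Reduction of a dienoate ester to the allylic alcohol with a dialkylaluminium hydride; silyl ethers and the diene are inert and no stereocentre is involved.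

Step 10
Reactants: 13 (2E,4E)-3-methyl-5-{(1R,2R,5R)-2-methyl-2-(triethylsilyloxy)-5-[2-(triethylsilyloxy)propan-2-yl]cyclopentyl}penta-2,4-dien-1-ol
Product: 15 [(2E,4E)-3-methyl-5-{(1R,2R,5R)-2-methyl-2-(triethylsilyloxy)-5-[2-(triethylsilyloxy)propan-2-yl]cyclopentyl}penta-2,4-dien-1-yl]triphenylphosphonium bromide, via allylic bromide 14 (not isolated)
Conditions: CBr4, PPh3, CH2Cl2, −20 °C; then PPh3, rt, dark
Reagents that add atoms: tetrabromomethane, BrC(Br)(Br)Br; triphenylphosphine, c1ccc(cc1)P(c1ccccc1)c1ccccc1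
Why: Appel bromination of the primary allylic alcohol under neutral conditions followed by SN2 quaternisation of triphenylphosphine; avoiding acid keeps the silyl ethers on and prevents an allyl cation that the C1 oxygen could trap, and the labile dienyl bromide is used as formed.

Step 11
Reactants: 16 pseudoionone, (3E,5E)-6,10-dimethylundeca-3,5,9-trien-2-one
Product: 17 (4E,6E)-3,7,11-trimethyldodeca-1,4,6,10-tetraen-3-ol (racemic at C3)
Conditions: CH2=CHMgBr, THF, −20 → 0 °C; aq. NH4Cl
Reagents that add atoms: vinylmagnesium bromide, C=C[Mg]Br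
Why: Grignard 1,2-addition of a vinyl nucleophile to the dienone carbonyl, which supplies the two carbons (C10′, C11′) missing between the C13 ketone and the C10 dialdehyde; the carbinol centre formed is racemic and is erased in the next step.

Step 12
Reactants: 17 (4E,6E)-3,7,11-trimethyldodeca-1,4,6,10-tetraen-3-ol
Product: 18 [(2E,4E,6E)-3,7,11-trimethyldodeca-2,4,6,10-tetraen-1-yl]triphenylphosphonium bromide
Conditions: Ph3P·HBr, MeOH, rt
Reagents that add atoms: triphenylphosphine hydrobromide, [Br-].[PH+](c1ccccc1)(c1ccccc1)c1ccccc1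
Why: Allylic phosphonium salt formation with allylic transposition (ionisation of the protonated tertiary bis-allylic alcohol and capture by triphenylphosphine at the primary terminus); the conjugated (2E) salt should predominate and is purified by crystallisation.

Step 13
Reactants: 18 [(2E,4E,6E)-3,7,11-trimethyldodeca-2,4,6,10-tetraen-1-yl]triphenylphosphonium bromide; 19 (2E,4E,6E)-2,7-dimethylocta-2,4,6-trienedial
Product: 21 (2E,4E,6E,8E,10E,12E,14E)-2,7,11,15,19-pentamethylicosa-2,4,6,8,10,12,14,18-octaenal (12′-apo-ψ-caroten-12′-al), via phosphorus ylide 20 (not isolated)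
Conditions: 19 (2 equiv), NaOMe, CH2Cl2/MeOH, 0 °C → rt; then heptane, reflux (Z → E)
Reagents that add atoms: none
Why: Wittig olefination of one formyl group of the symmetrical dialdehyde, used in excess to favour mono-condensation; the new C11′=C12′ bond forms as an E/Z mixture and its sterically hindered Z isomer should isomerise thermally to the all-E aldehyde.

Step 14
Reactants: 15 [(2E,4E)-3-methyl-5-{(1R,2R,5R)-2-methyl-2-(triethylsilyloxy)-5-[2-(triethylsilyloxy)propan-2-yl]cyclopentyl}penta-2,4-dien-1-yl]triphenylphosphonium bromide; 21 12′-apo-ψ-caroten-12′-al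
Product: 23 (all-E,2R,5R,6R)-1,5-bis(triethylsilyloxy)-2,6-cyclolycopene (bis-silyl ether of the target), via phosphorus ylide 22 (not isolated)
Conditions: NaOMe, CH2Cl2/MeOH, rt, dark; then heptane, reflux (Z → E)
Reagents that add atoms: none
Why: Wittig union of the two halves; tertiary triethylsilyl ethers tolerate methoxide, the new C11=C12 bond forms as an E/Z mixture whose hindered Z component should isomerise thermally to all-E, and no ring stereocentre is affected.

Step 15
Reactants: 23 (all-E,2R,5R,6R)-1,5-bis(triethylsilyloxy)-2,6-cyclolycopene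
Product: 24 (all-E,2R,5R,6R)-2,6-cyclolycopene-1,5-diol (target)
Conditions: Bu4NF, THF, rt → 40 °C, dark, argon
Reagents that add atoms: none
Why: Fluoride-induced desilylation of the two tertiary silyl ethers; the non-acidic conditions avoid ionisation or cyclisation of the polyene diol and leave C2, C5 and C6 untouched.

Compound list
1 | (+)-2-carene, (1S,6R)-3,7,7-trimethylbicyclo[4.1.0]hept-2-ene | CC1=C[C@H]2[C@@H](CC1)C2(C)C | starting material
2 | (+)-trans-2-carene oxide, (1S,2S,3R,6R)-2,3-epoxycarane | C[C@@]12CC[C@@H]3[C@@H](C3(C)C)[C@@H]1O2 | intermediate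
3 | (1R,4R)-1-methyl-4-(prop-1-en-2-yl)cyclohex-2-en-1-ol | C[C@@]1(O)CC[C@@H](C(C)=C)C=C1 | intermediate
4 | triethyl{[(1R,4R)-1-methyl-4-(prop-1-en-2-yl)cyclohex-2-en-1-yl]oxy}silane | C[C@@]1(O[Si](CC)(CC)CC)CC[C@@H](C(C)=C)C=C1 | intermediate
5 | 2-[(1R,4R)-4-methyl-4-(triethylsilyloxy)cyclohex-2-en-1-yl]propan-2-yl hydroperoxide | C[C@@]1(O[Si](CC)(CC)CC)CC[C@@H](C(C)(C)OO)C=C1 | intermediate
6 | 2-[(1R,4R)-4-methyl-4-(triethylsilyloxy)cyclohex-2-en-1-yl]propan-2-ol | C[C@@]1(O[Si](CC)(CC)CC)CC[C@@H](C(C)(C)O)C=C1 | intermediate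
7 | (1R,2R,3R,4R)-2,3-epoxy-1-(triethylsilyloxy)-p-menthan-8-ol | C[C@@]1(O[Si](CC)(CC)CC)CC[C@@H](C(C)(C)O)[C@H]2O[C@@H]12 | intermediate
8 | (1R,2R,3R,4R)-2,3-epoxy-1,8-bis(triethylsilyloxy)-p-menthane | C[C@@]1(O[Si](CC)(CC)CC)CC[C@@H](C(C)(C)O[Si](CC)(CC)CC)[C@H]2O[C@@H]12 | intermediate
9 | (1R,2R,5R)-2-methyl-2-(triethylsilyloxy)-5-[2-(triethylsilyloxy)propan-2-yl]cyclopentane-1-carbaldehyde | O=C[C@@H]1[C@H](C(C)(C)O[Si](CC)(CC)CC)CC[C@@]1(C)O[Si](CC)(CC)CC | intermediate
10 | ethyl (2E)-4-(diethoxyphosphoryl)-3-methylbut-2-enoate | CCOC(=O)/C=C(C)/CP(=O)(OCC)OCC | starting material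
11 | lithium salt of 10 (carbanion at C4) | [Li+].CCOC(=O)/C=C(C)/[CH-]P(=O)(OCC)OCC | intermediate
12 | ethyl (2E,4E)-3-methyl-5-{(1R,2R,5R)-2-methyl-2-(triethylsilyloxy)-5-[2-(triethylsilyloxy)propan-2-yl]cyclopentyl}penta-2,4-dienoate | CCOC(=O)/C=C(C)/C=C/[C@@H]1[C@H](C(C)(C)O[Si](CC)(CC)CC)CC[C@@]1(C)O[Si](CC)(CC)CC | intermediate
13 | (2E,4E)-3-methyl-5-{(1R,2R,5R)-2-methyl-2-(triethylsilyloxy)-5-[2-(triethylsilyloxy)propan-2-yl]cyclopentyl}penta-2,4-dien-1-ol | OC/C=C(C)/C=C/[C@@H]1[C@H](C(C)(C)O[Si](CC)(CC)CC)CC[C@@]1(C)O[Si](CC)(CC)CC | intermediate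
14 | (1R,2R,5R)-1-[(1E,3E)-5-bromo-3-methylpenta-1,3-dien-1-yl]-2-methyl-2-(triethylsilyloxy)-5-[2-(triethylsilyloxy)propan-2-yl]cyclopentane | BrC/C=C(C)/C=C/[C@@H]1[C@H](C(C)(C)O[Si](CC)(CC)CC)CC[C@@]1(C)O[Si](CC)(CC)CC | intermediate
15 | [(2E,4E)-3-methyl-5-{(1R,2R,5R)-2-methyl-2-(triethylsilyloxy)-5-[2-(triethylsilyloxy)propan-2-yl]cyclopentyl}penta-2,4-dien-1-yl]triphenylphosphonium bromide | c1ccccc1[P+](c1ccccc1)(c1ccccc1)C/C=C(C)/C=C/[C@@H]1[C@H](C(C)(C)O[Si](CC)(CC)CC)CC[C@@]1(C)O[Si](CC)(CC)CC.[Br-] | intermediate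
16 | pseudoionone, (3E,5E)-6,10-dimethylundeca-3,5,9-trien-2-one | CC(C)=CCC/C(C)=C/C=C/C(C)=O | starting material
17 | (4E,6E)-3,7,11-trimethyldodeca-1,4,6,10-tetraen-3-ol (racemic) | CC(C)=CCC/C(C)=C/C=C/C(C)(O)C=C | intermediate
18 | [(2E,4E,6E)-3,7,11-trimethyldodeca-2,4,6,10-tetraen-1-yl]triphenylphosphonium bromide | CC(C)=CCC/C(C)=C/C=C/C(C)=C/C[P+](c1ccccc1)(c1ccccc1)c1ccccc1.[Br-] | intermediate
19 | (2E,4E,6E)-2,7-dimethylocta-2,4,6-trienedial | O=C/C(C)=C/C=C/C=C(C)/C=O | starting material
20 | ylide of 18, [(2E,4E,6E)-3,7,11-trimethyldodeca-2,4,6,10-tetraen-1-ylidene]triphenylphosphorane | CC(C)=CCC/C(C)=C/C=C/C(C)=C/C=P(c1ccccc1)(c1ccccc1)c1ccccc1 | intermediate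
21 | (2E,4E,6E,8E,10E,12E,14E)-2,7,11,15,19-pentamethylicosa-2,4,6,8,10,12,14,18-octaenal | CC(C)=CCC/C(C)=C/C=C/C(C)=C/C=C/C(C)=C/C=C/C=C(C)/C=O | intermediate
22 | ylide of 15, [(2E,4E)-3-methyl-5-{(1R,2R,5R)-2-methyl-2-(triethylsilyloxy)-5-[2-(triethylsilyloxy)propan-2-yl]cyclopentyl}penta-2,4-dien-1-ylidene]triphenylphosphorane | c1ccccc1P(c1ccccc1)(c1ccccc1)=C/C=C(C)/C=C/[C@@H]1[C@H](C(C)(C)O[Si](CC)(CC)CC)CC[C@@]1(C)O[Si](CC)(CC)CC | intermediate
23 | (all-E,2R,5R,6R)-1,5-bis(triethylsilyloxy)-2,6-cyclolycopene | CC(C)=CCC/C(C)=C/C=C/C(C)=C/C=C/C(C)=C/C=C/C=C(C)/C=C/C=C(C)/C=C/[C@@H]1[C@H](C(C)(C)O[Si](CC)(CC)CC)CC[C@@]1(C)O[Si](CC)(CC)CC | intermediate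
24 | (all-E,2R,5R,6R)-2,6-cyclolycopene-1,5-diol | CC(C)=CCC/C(C)=C/C=C/C(C)=C/C=C/C(C)=C/C=C/C=C(C)/C=C/C=C(C)/C=C/[C@@H]1[C@H](C(C)(C)O)CC[C@@]1(C)O | target

Total step count: 15. Longest linear sequence: 12 steps (steps 1–10, 14 and 15); the C25 aldehyde branch (steps 11–13) joins at step 14.

Steps most likely to fail

Step 7. The epoxide may ionise at the carbon next to the siloxy centre, a hydride shift may compete with the shift of the ring bond (giving ketones), or the formyl-bearing centre may epimerise on the Lewis acid. The fallback sets out from 6 and comes back at 9, and replaces the concerted shift by a stepwise halohydrin ring contraction on the other epoxide diastereomer. Alcohol 6 is silylated (Et3SiOTf, 2,6-lutidine, CH2Cl2, −78 °C) to the bis(triethylsilyl) ether of the cyclohexene F1. With no free hydroxyl to direct it, mCPBA/NaHCO3 should attack the face away from the pseudo-axial C1 methyl and the side chain and give the diastereomeric epoxide F2. MgBr2·OEt2 in Et2O should then open F2 by trans-diaxial attack of bromide at C3 (C2 is neopentyl-like and shielded), giving the bromomagnesium alkoxide of the bromohydrin F3. On warming in toluene the C1–C2 bond displaces bromide from C3 with a second inversion, the classical magnesium-halohydrin contraction of cyclohexene oxides to cyclopentanecarbaldehydes. Two inversions at C3 starting from the opposite epoxide lead to the same aldehyde 9.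

Step 8. The phosphonate anion may enolise the hindered β-siloxy aldehyde instead of adding to it, which would epimerise C6 or expel the C5 silyloxy group, and addition to the crowded formyl group may simply be slow. The fallback sets out from 9 and comes back at 12 and avoids basic carbanions altogether. Takai olefination (CHI3, CrCl2, THF, 0 °C) should convert 9 into the (E)-iodoalkene F4. Stille coupling of F4 with ethyl (2E)-3-(tributylstannyl)but-2-enoate (Pd(PPh3)4, CuI, DMF, rt) then forms the C8–C9 bond with retention of both alkene geometries and gives ester 12.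

Step 2. The C8 cation may lose the ring proton at C4 (erasing the only carried stereocentre) instead of a methyl proton, and the tertiary allylic alcohol formed can ionise again and dehydrate towards aromatic by-products. The fallback sets out from 2 and comes back at 6, bypassing steps 2–4 by trapping the cation with a nucleophile instead of letting it eliminate. Solvolysis of 2 in acetic acid buffered with NaOAc at rt should capture the cation as the tertiary acetate and give the hydroxy acetate F5. Silylation of the free C1 hydroxyl (Et3SiOTf, 2,6-lutidine, CH2Cl2, −78 °C) gives the silyl ether acetate F6. Reductive removal of the acetate with LiAlH4 (Et2O, 0 °C) gives alcohol 6.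

Further compounds
F1 | step 7 | triethyl{[(1R,4R)-1-methyl-4-[2-(triethylsilyloxy)propan-2-yl]cyclohex-2-en-1-yl]oxy}silane | C[C@@]1(O[Si](CC)(CC)CC)CC[C@@H](C(C)(C)O[Si](CC)(CC)CC)C=C1
F2 | step 7 | (1R,2S,3S,4R)-2,3-epoxy-1,8-bis(triethylsilyloxy)-p-menthane (oxirane trans to the side chain) | C[C@@]1(O[Si](CC)(CC)CC)CC[C@@H](C(C)(C)O[Si](CC)(CC)CC)[C@@H]2O[C@H]12
F3 | step 7 | (1R,2R,3R,4S)-3-bromo-1,8-bis(triethylsilyloxy)-p-menthan-2-ol (bromine cis to the side chain) | C[C@@]1(O[Si](CC)(CC)CC)CC[C@@H](C(C)(C)O[Si](CC)(CC)CC)[C@@H](Br)[C@@H]1O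
F4 | step 8 | (1S,2R,5R)-1-[(E)-2-iodoethenyl]-2-methyl-2-(triethylsilyloxy)-5-[2-(triethylsilyloxy)propan-2-yl]cyclopentane (same ring configuration as 9) | I/C=C/[C@@H]1[C@H](C(C)(C)O[Si](CC)(CC)CC)CC[C@@]1(C)O[Si](CC)(CC)CC
F5 | step 2 | 2-[(1R,4R)-4-hydroxy-4-methylcyclohex-2-en-1-yl]propan-2-yl acetate | C[C@@]1(O)CC[C@@H](C(C)(C)OC(C)=O)C=C1
F6 | step 2 | 2-[(1R,4R)-4-methyl-4-(triethylsilyloxy)cyclohex-2-en-1-yl]propan-2-yl acetate | C[C@@]1(O[Si](CC)(CC)CC)CC[C@@H](C(C)(C)OC(C)=O)C=C1
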